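**Strategy.** The dihydropyran ring is disconnected at its O1–C2 ether bond, which leads back to an achiral 2-(2-arylallyl)phenol. The key step exploits two features: C3 is a benzylic CH on the electron-rich ring B, flanked by the methylenes C2 and C4, and O1 is an ortho phenol of ring A. Carrying C2=C3 as a 1,1-disubstituted alkene, one photoredox operation (radical-cation 6-endo attack of O1–H on C2, then enantioselective hydrogen-atom transfer to the C3 radical) closes the ring and sets the only stereocentre without any change of oxidation level. The 1,1-dimethylallyl group is unmasked afterwards by Claisen rearrangement of a 4'-O-prenyl ether.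

Key step: step 8

Remark: the target is taken as the (3R)-isoflavan (C3 is its only stereocentre), and 2',3',4'-trihydroxyacetophenone, prenyl bromide and 4-bromoresorcinol are taken as commercial.

Step 1
Reactants: 1 2',3',4'-trihydroxyacetophenone; 2 prenyl bromide (1-bromo-3-methylbut-2-ene)
Product: 3 1-[2,3-dihydroxy-4-(3-methylbut-2-enyloxy)phenyl]ethanone
Conditions: NaHCO3, KI (cat.), DMF, 40 °C
Reagents that add atoms: none
Why: Williamson etherification should occur at the 4-OH, the most acidic phenol (para to the acetyl group and not hydrogen-bonded to it), while the chelated 2-OH and the flanked 3-OH stay free.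

Step 2
Reactants: 3 1-[2,3-dihydroxy-4-(3-methylbut-2-enyloxy)phenyl]ethanone
Product: 4 1-[2-hydroxy-3-(methoxymethoxy)-4-(3-methylbut-2-enyloxy)phenyl]ethanone
Conditions: MOMCl, K2CO3, acetone, 0 °C to rt
Reagents that add atoms: chloromethyl methyl ether (MOMCl), COCCl
Why: O-alkylation (MOM ether formation) should take the 3-OH because the 2-OH is held in a strong hydrogen bond to the acetyl carbonyl and reacts last.

Step 3
Reactants: 4 1-[2-hydroxy-3-(methoxymethoxy)-4-(3-methylbut-2-enyloxy)phenyl]ethanone
Product: 5 1-[2-methoxy-3-(methoxymethoxy)-4-(3-methylbut-2-enyloxy)phenyl]ethanone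
Conditions: MeI, K2CO3, DMF, 45 °C
Reagents that add atoms: iodomethane, CI
Why: Williamson methylation of the remaining chelated phenol with a small electrophile in a dipolar aprotic solvent should complete the oxygenation pattern of ring B.

Step 4
Reactants: 6 4-bromoresorcinol (4-bromobenzene-1,3-diol)
Product: 7 1-bromo-2,4-bis(triisopropylsilyloxy)benzene
Conditions: NaH, TIPSCl, THF, 0 °C to rt
Reagents that add atoms: chlorotriisopropylsilane (TIPSCl), CC(C)[Si](Cl)(C(C)C)C(C)C
Why: O-silylation of both phenoxides should give base-stable, fluoride-labile ethers that are orthogonal to the MOM acetal and the prenyl ether of ring B.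

Step 5
Reactants: 5 1-[2-methoxy-3-(methoxymethoxy)-4-(3-methylbut-2-enyloxy)phenyl]ethanone; 7 1-bromo-2,4-bis(triisopropylsilyloxy)benzene
Product: 8 2-[2,4-bis(triisopropylsilyloxy)phenyl]-1-[2-methoxy-3-(methoxymethoxy)-4-(3-methylbut-2-enyloxy)phenyl]ethanone
Conditions: Pd(OAc)2 (cat.), XPhos, K3PO4, toluene, 80 °C
Reagents that add atoms: none
Why: Palladium-catalysed α-arylation of the methyl ketone enolate should form the C4–C4a bond, and mono-arylation is favoured because the enolate of the product is more hindered and less nucleophilic.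

Step 6
Reactants: 8 2-[2,4-bis(triisopropylsilyloxy)phenyl]-1-[2-methoxy-3-(methoxymethoxy)-4-(3-methylbut-2-enyloxy)phenyl]ethanone
Product: 9 1-{3-[2,4-bis(triisopropylsilyloxy)phenyl]prop-1-en-2-yl}-2-methoxy-3-(methoxymethoxy)-4-(3-methylbut-2-enyloxy)benzene
Conditions: Cp2TiMe2, toluene/THF, 70 °C, dark
Reagents that add atoms: dimethyltitanocene (Cp2TiMe2), C[Ti](C)(C1C=CC=C1)C1C=CC=C1
Why: Petasis methylenation should convert the hindered, easily enolised ketone into the C2=C3 1,1-disubstituted alkene through the non-basic titanium methylidene, which avoids enolisation.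

Step 7
Reactants: 9 1-{3-[2,4-bis(triisopropylsilyloxy)phenyl]prop-1-en-2-yl}-2-methoxy-3-(methoxymethoxy)-4-(3-methylbut-2-enyloxy)benzene
Product: 10 4-{2-[2-methoxy-3-(methoxymethoxy)-4-(3-methylbut-2-enyloxy)phenyl]prop-2-en-1-yl}benzene-1,3-diol
Conditions: TBAF, AcOH, THF, 0 °C
Reagents that add atoms: none
Why: Fluoride-mediated desilylation buffered with acetic acid should free both phenols of ring A without touching the MOM acetal, the prenyl ether or the acid-sensitive 1,1-disubstituted alkene.

Step 8
Reactants: 10 4-{2-[2-methoxy-3-(methoxymethoxy)-4-(3-methylbut-2-enyloxy)phenyl]prop-2-en-1-yl}benzene-1,3-diol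
Product: 11 (3R)-3-[2-methoxy-3-(methoxymethoxy)-4-(3-methylbut-2-enyloxy)phenyl]-3,4-dihydro-2H-chromen-7-ol
Conditions: 9-mesityl-3,6-di-tert-butyl-10-phenylacridinium tetrafluoroborate (5 mol%), homochiral 2'-methoxy-1,1'-binaphthalene-2-thiol (20 mol%), 2,6-lutidine (10 mol%), 1,2-dichloroethane (0.02 M), 450 nm LEDs, 0 °C, argon
Reagents that add atoms: none
Why: Proposed new method: the excited acridinium should oxidise the ring-B-conjugated C2=C3 alkene of 10 to its radical cation, the ortho phenol O1–H of ring A adds to the terminal carbon C2 and loses its proton, and the resulting tertiary benzylic C3 radical takes a hydrogen atom from the arenethiol, whose thiyl radical re-oxidises the acridine radical and whose thiolate picks up the proton. The closest known reaction type is the acridinium-photoredox anti-Markovnikov hydroetherification of alkenols run with an achiral hydrogen-atom donor, taken together with the known enantioselective hydrogen-atom transfer from homochiral thiols to prochiral carbon radicals; new is the use of a chiral arenethiol to fix a benzylic stereocentre in this cyclisation. The dihydropyran ring closes in the 6-endo-trig mode through the O1–C2 bond. The C3 stereocentre is set under catalyst control by face-selective hydrogen delivery from the thiol inside its binaphthyl pocket; the sense of induction cannot be predicted, so the thiol enantiomer that delivers 3R is the one used. The step needs anti-Markovnikov regioselectivity (O1 to C2, not 5-exo to C3), which the radical-cation polarity secures because attack at the unsubstituted terminus leaves the aryl-stabilised tertiary radical. It also needs chemoselectivity, which is secured because the 7-OH cannot reach the alkene, the isolated prenyl double bond is much harder to oxidise than the aryl alkene, and the arenethiyl radical is too weak to re-abstract the new C3–H.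

Step 9
Reactants: 11 (3R)-3-[2-methoxy-3-(methoxymethoxy)-4-(3-methylbut-2-enyloxy)phenyl]-3,4-dihydro-2H-chromen-7-ol
Product: 13 (3R)-3-[4-hydroxy-2-methoxy-3-(methoxymethoxy)-5-(2-methylbut-3-en-2-yl)phenyl]-3,4-dihydro-2H-chromen-7-ol, via ortho-dienone 12 (not isolated)
Conditions: N,N-diethylaniline, 185 °C, sealed tube, argon
Reagents that add atoms: none
Why: Aromatic Claisen rearrangement ([3,3]-sigmatropic shift) of the aryl prenyl ether should deliver the inverted 1,1-dimethylallyl group to C5', the only free ortho position, and tautomerisation of the dienone returns the 4'-phenol while C3 is untouched.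

Step 10
Reactants: 13 (3R)-3-[4-hydroxy-2-methoxy-3-(methoxymethoxy)-5-(2-methylbut-3-en-2-yl)phenyl]-3,4-dihydro-2H-chromen-7-ol
Product: 14 (3R)-3-[3,4-dihydroxy-2-methoxy-5-(2-methylbut-3-en-2-yl)phenyl]-3,4-dihydro-2H-chromen-7-ol (CNP0167796.1)
Conditions: HCl (1 M in MeOH), 40 °C, argon
Reagents that add atoms: none
Why: Acid-catalysed acetal exchange (MOM ether cleavage) in methanol should free the 3'-phenol under conditions too mild to protonate the monosubstituted alkene or to epimerise C3.

**Compound list**

1 | 2',3',4'-trihydroxyacetophenone | CC(=O)c1ccc(O)c(O)c1O | starting material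
2 | prenyl bromide (1-bromo-3-methylbut-2-ene) | CC(C)=CCBr | starting material
3 | 1-[2,3-dihydroxy-4-(3-methylbut-2-enyloxy)phenyl]ethanone | CC(=O)c1ccc(OCC=C(C)C)c(O)c1O | intermediate
4 | 1-[2-hydroxy-3-(methoxymethoxy)-4-(3-methylbut-2-enyloxy)phenyl]ethanone | CC(=O)c1ccc(OCC=C(C)C)c(OCOC)c1O | intermediate
5 | 1-[2-methoxy-3-(methoxymethoxy)-4-(3-methylbut-2-enyloxy)phenyl]ethanone | CC(=O)c1ccc(OCC=C(C)C)c(OCOC)c1OC | intermediate
6 | 4-bromoresorcinol (4-bromobenzene-1,3-diol) | Oc1ccc(Br)c(O)c1 | starting material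
7 | 1-bromo-2,4-bis(triisopropylsilyloxy)benzene | CC(C)[Si](Oc1ccc(Br)c(O[Si](C(C)C)(C(C)C)C(C)C)c1)(C(C)C)C(C)C | intermediate
8 | 2-[2,4-bis(triisopropylsilyloxy)phenyl]-1-[2-methoxy-3-(methoxymethoxy)-4-(3-methylbut-2-enyloxy)phenyl]ethanone | COc1c(C(=O)Cc2ccc(O[Si](C(C)C)(C(C)C)C(C)C)cc2O[Si](C(C)C)(C(C)C)C(C)C)ccc(OCC=C(C)C)c1OCOC | intermediate
9 | 1-{3-[2,4-bis(triisopropylsilyloxy)phenyl]prop-1-en-2-yl}-2-methoxy-3-(methoxymethoxy)-4-(3-methylbut-2-enyloxy)benzene | COc1c(C(=C)Cc2ccc(O[Si](C(C)C)(C(C)C)C(C)C)cc2O[Si](C(C)C)(C(C)C)C(C)C)ccc(OCC=C(C)C)c1OCOC | intermediate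
10 | 4-{2-[2-methoxy-3-(methoxymethoxy)-4-(3-methylbut-2-enyloxy)phenyl]prop-2-en-1-yl}benzene-1,3-diol | COc1c(C(=C)Cc2ccc(O)cc2O)ccc(OCC=C(C)C)c1OCOC | intermediate
11 | (3R)-3-[2-methoxy-3-(methoxymethoxy)-4-(3-methylbut-2-enyloxy)phenyl]-3,4-dihydro-2H-chromen-7-ol | COc1c([C@@H]2COc3cc(O)ccc3C2)ccc(OCC=C(C)C)c1OCOC | intermediate
12 | 4-[(3R)-7-hydroxy-3,4-dihydro-2H-chromen-3-yl]-3-methoxy-2-(methoxymethoxy)-6-(2-methylbut-3-en-2-yl)cyclohexa-2,4-dien-1-one (ortho-dienone, not isolated) | COC1=C(OCOC)C(=O)C(C(C)(C)C=C)C=C1[C@@H]1COc2cc(O)ccc2C1 | intermediate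
13 | (3R)-3-[4-hydroxy-2-methoxy-3-(methoxymethoxy)-5-(2-methylbut-3-en-2-yl)phenyl]-3,4-dihydro-2H-chromen-7-ol | COc1c([C@@H]2COc3cc(O)ccc3C2)cc(C(C)(C)C=C)c(O)c1OCOC | intermediate
14 | (3R)-3-[3,4-dihydroxy-2-methoxy-5-(2-methylbut-3-en-2-yl)phenyl]-3,4-dihydro-2H-chromen-7-ol | C=CC(C)(C)c1cc([C@@H]2COc3cc(O)ccc3C2)c(OC)c(O)c1O | target

**Step count and risks**

Total step count: 10. Longest linear sequence: 9 steps (steps 1, 2, 3, 5, 6, 7, 8, 9, 10 from compound 1); step 4 is a one-step side branch.

Steps most likely to fail: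

1. Step 8 (proposed new method). The hydrogen-atom transfer may show poor facial selectivity, because the two faces of the flat C3 radical differ only by the O1–C2 and C4–ring A flanks. Material may also be lost by oxidative coupling of the free resorcinol ring or by a dark, acid-catalysed Markovnikov closure. The fallback uses known chemistry, sets out from 9 and comes back at 11. Cobalt-hydride asymmetric hydroboration of 9 (CoCl2 complex of a homochiral iminopyridine–oxazoline ligand, NaBHEt3, HBpin, THF, rt) should add boron to C2 and hydrogen to C3 and give 2-[(2R)-3-[2,4-bis(triisopropylsilyloxy)phenyl]-2-[2-methoxy-3-(methoxymethoxy)-4-(3-methylbut-2-enyloxy)phenyl]propyl]-4,4,5,5-tetramethyl-1,3,2-dioxaborolane F1; the trisubstituted prenyl alkene is inert to this catalyst. Oxidation with NaBO3 in THF/water should give (2R)-3-[2,4-bis(triisopropylsilyloxy)phenyl]-2-[2-methoxy-3-(methoxymethoxy)-4-(3-methylbut-2-enyloxy)phenyl]propan-1-ol F2. TBAF/AcOH should then give 4-[(2R)-3-hydroxy-2-[2-methoxy-3-(methoxymethoxy)-4-(3-methylbut-2-enyloxy)phenyl]propyl]benzene-1,3-diol F3. An intramolecular Mitsunobu etherification (PPh3, DIAD, THF, 0 °C, high dilution) closes the O1–C2 bond by 6-exo-tet displacement at the primary carbon, leaves C3 untouched and gives 11.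

2. Step 9. At 185 °C the freed 4'-phenol may add to the new vinyl group (dihydrobenzofuran formation), the prenyl group may be lost, or the electron-rich phenols may be oxidised. The fallback sets out from 11 and comes back at 13. It changes the reaction to a tandem rearrangement–acylation (Ac2O, NaOAc, N,N-diethylaniline, 180 °C, sealed tube): the 7-OH is acetylated first and the 4'-phenol is trapped as it forms, so no free phenol is present at high temperature. This should give (3R)-3-[4-acetoxy-2-methoxy-3-(methoxymethoxy)-5-(2-methylbut-3-en-2-yl)phenyl]-3,4-dihydro-2H-chromen-7-yl acetate F4. Methanolysis of both acetates (K2CO3, MeOH, 0 °C) returns 13.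

3. Step 5. Zerovalent palladium may ionise the aryl prenyl ether in the presence of the free enolate (deprenylation or C-prenylation), oxidative addition next to the bulky ortho-silyloxy group may be slow, and a second arylation may occur. The fallback sets out from 5 and 7 and comes back at 8. Ketone 5 is first converted (LiHMDS, TMSCl, THF, −78 °C) into [1-[2-methoxy-3-(methoxymethoxy)-4-(3-methylbut-2-enyloxy)phenyl]ethenyl]oxytrimethylsilane F5. This enol silane is then coupled with 7 by the known palladium-catalysed arylation of silyl enol ethers under fluoride activation without free base (Pd(OAc)2, P(t-Bu)3, ZnF2, DMF, 80 °C), which gives 8.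

**Further compounds**

F1 | step 8 | 2-[(2R)-3-[2,4-bis(triisopropylsilyloxy)phenyl]-2-[2-methoxy-3-(methoxymethoxy)-4-(3-methylbut-2-enyloxy)phenyl]propyl]-4,4,5,5-tetramethyl-1,3,2-dioxaborolane | COc1c([C@@H](Cc2ccc(O[Si](C(C)C)(C(C)C)C(C)C)cc2O[Si](C(C)C)(C(C)C)C(C)C)CB2OC(C)(C)C(C)(C)O2)ccc(OCC=C(C)C)c1OCOC
F2 | step 8 | (2R)-3-[2,4-bis(triisopropylsilyloxy)phenyl]-2-[2-methoxy-3-(methoxymethoxy)-4-(3-methylbut-2-enyloxy)phenyl]propan-1-ol | COc1c([C@@H](Cc2ccc(O[Si](C(C)C)(C(C)C)C(C)C)cc2O[Si](C(C)C)(C(C)C)C(C)C)CO)ccc(OCC=C(C)C)c1OCOC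
F3 | step 8 | 4-[(2R)-3-hydroxy-2-[2-methoxy-3-(methoxymethoxy)-4-(3-methylbut-2-enyloxy)phenyl]propyl]benzene-1,3-diol | COc1c([C@@H](Cc2ccc(O)cc2O)CO)ccc(OCC=C(C)C)c1OCOC
F4 | step 9 | (3R)-3-[4-acetoxy-2-methoxy-3-(methoxymethoxy)-5-(2-methylbut-3-en-2-yl)phenyl]-3,4-dihydro-2H-chromen-7-yl acetate | COc1c([C@@H]2COc3cc(OC(C)=O)ccc3C2)cc(C(C)(C)C=C)c(OC(C)=O)c1OCOC
F5 | step 5 | [1-[2-methoxy-3-(methoxymethoxy)-4-(3-methylbut-2-enyloxy)phenyl]ethenyl]oxytrimethylsilane | COc1c(C(=C)O[Si](C)(C)C)ccc(OCC=C(C)C)c1OCOC
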